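The data are simulated with constants of no real substance.

The closed, stirred vessel turned substrate into an intermediate, and the runs showed two captures competing for it. In dusk, other capture product stopped at 95.1% on a charge of 0.95 equiv of second nucleophile while target took the rest, so target did not draw on second nucleophile.

| flask | substrate | second nucleophile | solid first nucleophile | temperature | remark | time |
|---|---|---|---|---|---|---|
| midnight | 0.20 M | 0.95 equiv | 3 equiv | 58 °C | run made earlier |  |
| dusk | 0.80 M | 0.95 equiv | 3 equiv | 74 °C | run made earlier |  |
| autumn | 0.40 M | 0.95 equiv | 6 equiv | 58 °C | run made earlier |  |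
| cedar | 0.40 M | 0.950 equiv | 3.00 equiv | 65 °C |  | 4.0 h |
| larch | 0.40 M | 0.950 equiv | 3.00 equiv | 80 °C |  | 4.0 h |
| ash | 0.40 M | 0.950 equiv | 3.00 equiv | 50 °C |  | 4.0 h |

midnight run (percent of the substrate charged)

| time / h | other capture product / % | substrate / % | intermediate / % | target / % |
|---|---|---|---|---|
| 0.417 | 78.4 | 0.6 | 0.5 | 21.4 |
| 0.833 | 77.7 | 0.1 | 0 | 21.7 |
| 2.00 | 78.5 | 0.4 | 0 | 22.0 |
| 5.00 | 78.8 | 0.4 | 0 | 21.8 |

dusk run (percent of the substrate charged)

| time / min | other capture product / % | substrate / % | intermediate / % | target / % |
|---|---|---|---|---|
| 8.00 | 95.1 | 0.3 | 2.6 | 2.1 |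
| 15.0 | 94.2 | 0.5 | 0.6 | 5.2 |
| 40.0 | 95.2 | 0.2 | 0 | 4.5 |
| 90.0 | 95.1 | 0 | 0.6 | 5.3 |

autumn run (percent of the substrate charged)

| time / h | other capture product / % | substrate / % | intermediate / % | target / % |
|---|---|---|---|---|
| 0.667 | 87.8 | 0 | 0.1 | 13.2 |
| 1.50 | 86.1 | 0.4 | 0.1 | 12.1 |
| 3.00 | 85.9 | 0 | 0 | 13.0 |
| 5.00 | 86.3 | 0 | 0 | 12.9 |

(readings scatter by 0.5 percentage points)

- at the start none of the solid first nucleophile is in solution

* which of these there is most of at the end, counted by the substrate in it, cedar (other capture product / intermediate / target / substrate)
* which of these there is most of at the end, counted by the substrate in it, larch (other capture product / intermediate / target / substrate)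
* which of these there is most of at the end, counted by the substrate in it, ash (other capture product / intermediate / target / substrate)
* final amount of the leader among these, as a percentage of the substrate charged, in cedar
* final amount of the leader among these, as a percentage of the substrate charged, in larch
* final amount of the leader among these, as a percentage of the substrate charged, in ash

I wrote the split as one concentration K, a selectivity factor in molar units: target formed equals K times the logarithm of [second nucleophile] at the start over [second nucleophile] at the end. The last readings gave K as 0.0246 M in midnight and 0.0216 M in autumn, both at 58 °C, though autumn had twice the substrate concentration and twice the equivalents of solid first nucleophile. The value of K at which target and other capture product end level on this recipe, the tie concentration, is 0.268 M. That is 10.9 times the midnight reading, so I committed to other capture product leading, with ash, the coldest flask, the one to watch.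

The forecast, reasoning that “K therefore falls about 8% per °C”, named other capture product in cedar at 90.5%, other capture product in larch at 94.8%, and other capture product in ash at 80%, range 75% to 84%.

The flasks gave other capture product at 92.2% in cedar, other capture product at 95.0% in larch and other capture product at 74.8% in ash.

    second nucleophile + intermediate → other capture product (k = 19.7 /M/min, Ea = 48.0 kJ/mol)
    solid first nucleophile ⇌ first nucleophile, rate k2*(cs2 - [first nucleophile]) while solid is left; crystals form when [first nucleophile] > cs2 (solubility = 0.150 M, k = 0.0201 /min)
    first nucleophile + intermediate → target (k = 328 /M/min, Ea = 43.0 kJ/mol)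
    substrate → intermediate (k = 0.0847 /min, Ea = 107 kJ/mol)
    first nucleophile ⇌ dormant form (K = 0.770, k = 0.0373 /min, Ea = 90.0 kJ/mol, ΔH = −65.0 kJ/mol)
    (constants at 50 °C)

Ash ended with K at 0.0649 M, against the forecast's 0.043 M, yet only a quarter of the tie concentration. Target in ash already stood at 25.2% after 2.00 h, when [first nucleophile] was 0.0941 M, against 0.150 M after 40.0 h. Larch ended with K at 0.00265 M. Its neighbour charged with 0.570 equiv of second nucleophile has a tie concentration of 0.0954 M, far above that K, and it ended with 57.0% other capture product against 43.0% target.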